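**Retrosynthetic overview**
- The ester between the two halves is cut last: a seven-membered seco-anhydride of the vinyl-bearing diacid is opened at its less hindered carbonyl by the primary hydroxyl of the diol-bearing half.
- Both halves come from one allylic alcohol. Ring C (the tetrahydropyran) is closed either by Sharpless epoxidation and 6-exo epoxide opening (diol half) or by a palladium-catalysed allylic etherification (vinyl half).
- The allylic alcohol is assembled by a B-alkyl Suzuki–Miyaura coupling (C12–C13) of a ring B fragment with (Z)-3-iodobut-2-en-1-ol.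
- Ring B is elaborated from 2-methylcyclohexenone: C4–C5 by enantioconvergent Pd allylic alkylation, the C10 quaternary centre by Mukaiyama–Michael addition, C9–C11 by Pd enolate vinylation, the C8 carbinol by methylenation and oxymercuration.
- Ring order: ring B is present from the start, ring C is formed last in each half.

Assumption: atom labels C1–C17 follow labdane numbering (ring B = C5–C10; ring C = C8, C9, C11, C12, C13 and O; C1/C2 = the CH2CO2H arm on C10; C4/C3 = the CMe2CO2H arm on C5), and the ligand antipode written in step 18 is the expected one, to be confirmed by a pilot run with both antipodes. In step 5, whichever ligand antipode gives (S)-7 in such a run is meant.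

**Route**

Step 1
Reactants: 1 2-methylcyclohex-2-en-1-one
Product: 2 rac-2-methylcyclohex-2-en-1-ol
Conditions: NaBH4, CeCl3·7H2O, MeOH, 0 °C
Reagents that add atoms: none
Why: Luche 1,2-reduction of the enone gives the allylic alcohol cleanly, and no stereocontrol is needed because both enantiomers converge in step 5.

Step 2
Reactants: 2 rac-2-methylcyclohex-2-en-1-ol
Product: 3 rac-methyl 2-methylcyclohex-2-en-1-yl carbonate
Conditions: ClCO2Me, pyridine, CH2Cl2, 0 → 20 °C
Reagents that add atoms: methyl chloroformate COC(Cl)=O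
Why: Acylation of the secondary alcohol gives the allylic carbonate, the standard ionisable leaving group for Tsuji–Trost chemistry, which releases methoxide on ionisation.

Step 3
Reactants: 4 2-methylpropanoyl chloride
Product: 5 2-(trimethylsilyl)ethyl 2-methylpropanoate
Conditions: Me3SiCH2CH2OH, pyridine, DMAP (cat.), CH2Cl2, 0 → 20 °C
Reagents that add atoms: 2-(trimethylsilyl)ethanol C[Si](C)(C)CCO
Why: Acid chloride esterification installs the fluoride-labile 2-(trimethylsilyl)ethyl ester that is carried to the last step.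

Step 4
Reactants: 5 2-(trimethylsilyl)ethyl 2-methylpropanoate
Product: 6 silyl ketene acetal of 5
Conditions: LiN(iPr)2, Me3SiCl (in situ), THF, −78 → 20 °C
Reagents that add atoms: chlorotrimethylsilane C[Si](C)(C)Cl
Why: Enolisation with in situ O-silylation of a fully α-substituted ester gives the tetrasubstituted silyl ketene acetal without C-silylation.

Step 5
Reactants: 3 rac-methyl 2-methylcyclohex-2-en-1-yl carbonate, 6 silyl ketene acetal
Product: 7 2-(trimethylsilyl)ethyl 2-methyl-2-[(1S)-2-methylcyclohex-2-en-1-yl]propanoate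
Conditions: Pd2(dba)3·CHCl3 (2.5 mol %), DACH-phenyl Trost ligand (7.5 mol %; the antipode that gives the (1S) product), 6 (1.5 equiv), CH2Cl2, 0 → 20 °C
Reagents that add atoms: none
Why: Proposed new method: zerovalent palladium with the Trost ligand ionises either enantiomer of 3 to the same meso 2-methyl π-allyl complex, the methoxide released on decarboxylation desilylates 6 to an ester enolate ion-paired with the cationic complex, and the chiral pocket directs its outer-sphere attack to one of the two enantiotopic allyl termini, so the C4–C5 bond and the (S) centre at C5 are formed in one enantioconvergent step; the closest known reactions are the Trost asymmetric allylic alkylation of cyclic meso π-allyl electrophiles with malonates and the racemic Tsuji–Trost allylation of ketene silyl acetals by allyl carbonates.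

Step 6
Reactants: 7 cyclohexenyl ester
Product: 8 2-(trimethylsilyl)ethyl 2-methyl-2-[(1S)-2-methyl-4-oxocyclohex-2-en-1-yl]propanoate
Conditions: Rh2(cap)4 (dirhodium tetracaprolactamate, 1 mol %), t-BuOOH (5 equiv), K2CO3 (0.5 equiv), CH2Cl2, 20 °C
Reagents that add atoms: tert-butyl hydroperoxide CC(C)(C)OO
Why: Radical allylic C–H oxidation attacks the unhindered ring CH2 next to the vinylic CH (C8) and gives the conjugated enone without touching the C5 stereocentre.

Step 7
Reactants: 9 acetyl chloride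
Product: 10 2-(trimethylsilyl)ethyl acetate
Conditions: Me3SiCH2CH2OH, pyridine, CH2Cl2, 0 → 20 °C
Reagents that add atoms: 2-(trimethylsilyl)ethanol C[Si](C)(C)CCO
Why: Acid chloride esterification gives the acetate that will become the C1–C2 arm with the same protecting group as C3.

Step 8
Reactants: 10 2-(trimethylsilyl)ethyl acetate
Product: 11 silyl ketene acetal of 10
Conditions: LiN(iPr)2, Me3SiCl (in situ), THF/DMPU, −78 → 20 °C
Reagents that add atoms: chlorotrimethylsilane C[Si](C)(C)Cl
Why: Enolate O-silylation in the presence of the polar cosolvent gives the ketene silyl acetal needed as the Mukaiyama–Michael donor.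

Step 9
Reactants: 8 enone, 11 silyl ketene acetal, 12 bromoethene
Product: 16 α-vinyl ketone (3-ethenyl-4-oxocyclohexane diester), via TMS enol ether 13 (not isolated), via potassium enolate 14 (not isolated), via potassium dienolate 15 (not isolated)
Conditions: 11 (1.5 equiv), Tf2NH (2 mol %), CH2Cl2, −78 °C; evaporate; KOt-Bu (1.0 equiv), THF, −40 °C; Pd2(dba)3 (2.5 mol %), P(t-Bu)3 (10 mol %), 12 (4 equiv), KN(SiMe3)2 (1.1 equiv), −40 → 20 °C; AcOH, −78 °C
Reagents that add atoms: none
Why: A silyl triflimide-catalysed Mukaiyama–Michael addition delivers the acetate unit to C10 anti to the bulky C5 arm (quaternary centre with methyl cis to that arm), the regiodefined enolate is then vinylated at C9 by a palladium-catalysed enolate–alkenyl bromide coupling, and the product, held as its extended dienolate, is protonated kinetically at the α-carbon from the face opposite the axial C10 methyl so that the C9 vinyl group ends up equatorial.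

Step 10
Reactants: 16 α-vinyl ketone
Product: 17 exocyclic methylene compound (C8=CH2)
Conditions: Zn, CH2Br2, TiCl4, THF/CH2Cl2, 0 → 20 °C
Reagents that add atoms: dibromomethane BrCBr
Why: The non-basic Lombardo methylenation converts the hindered, epimerisable β,γ-unsaturated ketone into the 1,1-disubstituted alkene without enolisation, so C9 and the esters are untouched.

Step 11
Reactants: 17 exocyclic methylene compound
Product: 19 tertiary alcohol (C8 carbinol), via organomercurial 18 (not isolated)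
Conditions: Hg(OAc)2, THF/H2O, 20 °C; then NaBH4, 0.5 M NaOH, 0 °C
Reagents that add atoms: water O
Why: Markovnikov oxymercuration–demercuration hydrates the electron-rich 1,1-disubstituted alkene in preference to the hindered vinyl group, and water enters at C8 from the equatorial face away from the 1,3-diaxial C10 methyl, giving the carbinol with equatorial OH and axial methyl (8S).

Step 12
Reactants: 20 ethyl but-2-ynoate
Product: 21 ethyl (2Z)-3-iodobut-2-enoate
Conditions: NaI, AcOH, 115 °C
Reagents that add atoms: sodium iodide [Na+].[I-]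
Why: Conjugate anti-addition of HI to the ynoate gives the Z β-iodo enoate stereoselectively (hydroiodination).

Step 13
Reactants: 21 ethyl (2Z)-3-iodobut-2-enoate
Product: 22 (2Z)-3-iodobut-2-en-1-ol
Conditions: iBu2AlH (2.2 equiv), CH2Cl2, −78 °C
Reagents that add atoms: none
Why: Hydride 1,2-reduction of the ester gives the allylic alcohol with the Z geometry and the alkenyl iodide intact.

Step 14
Reactants: 19 tertiary alcohol, 22 (2Z)-3-iodobut-2-en-1-ol
Product: 24 Z-allylic alcohol (full C11–C15 side chain), via alkylborane 23 (not isolated)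
Conditions: 9-BBN (2.5 equiv), THF, 20 °C; then 22, PdCl2(dppf) (5 mol %), AsPh3 (10 mol %), Cs2CO3, DMF/H2O, 20 → 45 °C
Reagents that add atoms: none
Why: Anti-Markovnikov hydroboration of the only alkene followed by B-alkyl Suzuki–Miyaura coupling forms the C12–C13 bond with retention of the Z geometry, tolerates both free hydroxyls and creates no stereocentre.

Step 15
Reactants: 24 Z-allylic alcohol
Product: 25 (13S,14R)-epoxy alcohol
Conditions: Ti(OiPr)4 (10 mol %), D-(−)-diisopropyl tartrate (12 mol %), t-BuOOH, 4 Å molecular sieves, CH2Cl2, −20 °C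
Reagents that add atoms: tert-butyl hydroperoxide CC(C)(C)OO
Why: Sharpless asymmetric epoxidation of the Z-trisubstituted allylic alcohol is reagent-controlled and with the D-tartrate sets 13S and 14R, while the remote tertiary alcohol and the esters do not interfere.

Step 16
Reactants: 25 epoxy alcohol
Product: 26 diol diester (ring C closed; 13R,14R)
Conditions: (+)-10-camphorsulfonic acid (10 mol %), CH2Cl2, 0 °C
Reagents that add atoms: none
Why: Acid-catalysed 6-exo epoxide opening by the C8 tertiary hydroxyl at the tertiary epoxide carbon proceeds with inversion at C13 and leaves C14 untouched, which closes ring C and gives the 13R,14R diol (epoxide-opening etherification).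

Step 17
Reactants: 24 Z-allylic alcohol
Product: 27 tert-butyl allylic carbonate
Conditions: (t-BuOCO)2O, DMAP (10 mol %), CH2Cl2, 0 °C
Reagents that add atoms: di-tert-butyl dicarbonate CC(C)(C)OC(=O)OC(=O)OC(C)(C)C
Why: Chemoselective carbonate formation at the primary allylic hydroxyl (the hindered tertiary C8 hydroxyl is inert) installs a leaving group that releases non-nucleophilic tert-butoxide on ionisation.

Step 18
Reactants: 27 tert-butyl allylic carbonate
Product: 28 vinyl tetrahydropyran diester (ring C closed; 13R)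
Conditions: Pd2(dba)3·CHCl3 (2.5 mol %), (S,S)-ANDEN-phenyl Trost ligand (7.5 mol %), CH2Cl2, 0 → 20 °C
Reagents that add atoms: none
Why: Proposed new method: zerovalent palladium ionises the Z-allylic carbonate to a π-allyl complex whose faces exchange through the unsubstituted terminus, the released tert-butoxide deprotonates the C8 carbinol, and the Trost ligand pocket steers the 6-exo outer-sphere attack of this tertiary alkoxide on the fully substituted terminus anti to palladium so that ring C closes with the 13R vinyl-bearing centre under catalyst control; the closest known reactions are the Trost asymmetric O-allylation of phenols to 2-methyl-2-vinylchromans and palladium-catalysed cyclisations of primary or secondary hydroxy allylic carbonates to 2-vinyltetrahydropyrans, extended here to a hindered tertiary alcohol forming a bis-tertiary ether.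

Step 19
Reactants: 28 vinyl tetrahydropyran diester
Product: 29 vinyl diacid (monomeric 2,3-seco diacid)
Conditions: Bu4NF (4 equiv), THF, 20 °C; cold 0.5 M HCl work-up
Reagents that add atoms: none
Why: Fluoride-induced β-elimination cleaves both 2-(trimethylsilyl)ethyl esters, including the hindered one, and leaves the tertiary allylic ether and the vinyl group intact.

Step 20
Reactants: 29 vinyl diacid, 26 diol diester
Product: 31 ester-linked dimer with two 2-(trimethylsilyl)ethyl esters, via cyclic anhydride 30 (not isolated)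
Conditions: EDC·HCl (1.05 equiv), CH2Cl2, 0 → 20 °C; then 26 (1.0 equiv), DMAP (1.5 equiv), 20 °C
Reagents that add atoms: none
Why: Carbodiimide dehydration gives the seven-membered 2,3-anhydride, and DMAP-catalysed alcoholysis by the primary C15 hydroxyl of 26 occurs at the CH2-bound C2 carbonyl and not at the pivaloyl-like C3 carbonyl or through the hindered secondary hydroxyl, which gives the C2 ester and frees the C3 acid (regioselective anhydride opening, Steglich-type acylation).

Step 21
Reactants: 31 ester-linked dimer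
Product: 32 target CNP0271961.2
Conditions: Bu4NF (6 equiv), THF, 0 → 20 °C; cold 0.5 M HCl work-up
Reagents that add atoms: none
Why: Fluoride removes the two remaining 2-(trimethylsilyl)ethyl esters by β-elimination without cleaving the internal ester, and no stereocentre is touched.

**Compound list**
1 | 2-methylcyclohex-2-en-1-one | CC1=CCCCC1=O | starting material
2 | rac-2-methylcyclohex-2-en-1-ol | CC1=CCCCC1O | intermediate
3 | rac-methyl 2-methylcyclohex-2-en-1-yl carbonate | COC(=O)OC1CCCC=C1C | intermediate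
4 | 2-methylpropanoyl chloride | CC(C)C(Cl)=O | starting material
5 | 2-(trimethylsilyl)ethyl 2-methylpropanoate | CC(C)C(=O)OCC[Si](C)(C)C | intermediate
6 | trimethyl({2-methyl-1-[2-(trimethylsilyl)ethoxy]prop-1-en-1-yl}oxy)silane | CC(C)=C(O[Si](C)(C)C)OCC[Si](C)(C)C | intermediate
7 | 2-(trimethylsilyl)ethyl 2-methyl-2-[(1S)-2-methylcyclohex-2-en-1-yl]propanoate | CC1=CCCC[C@@H]1C(C)(C)C(=O)OCC[Si](C)(C)C | intermediate
8 | 2-(trimethylsilyl)ethyl 2-methyl-2-[(1S)-2-methyl-4-oxocyclohex-2-en-1-yl]propanoate | CC1=CC(=O)CC[C@@H]1C(C)(C)C(=O)OCC[Si](C)(C)C | intermediate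
9 | acetyl chloride | CC(Cl)=O | starting material
10 | 2-(trimethylsilyl)ethyl acetate | CC(=O)OCC[Si](C)(C)C | intermediate
11 | trimethyl({1-[2-(trimethylsilyl)ethoxy]ethenyl}oxy)silane | C=C(O[Si](C)(C)C)OCC[Si](C)(C)C | intermediate
12 | bromoethene (vinyl bromide) | C=CBr | starting material
13 | 2-(trimethylsilyl)ethyl 2-methyl-2-[(1S,2R)-2-methyl-2-{2-oxo-2-[2-(trimethylsilyl)ethoxy]ethyl}-4-[(trimethylsilyl)oxy]cyclohex-3-en-1-yl]propanoate | C[C@]1(CC(=O)OCC[Si](C)(C)C)C=C(O[Si](C)(C)C)CC[C@@H]1C(C)(C)C(=O)OCC[Si](C)(C)C | intermediate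
14 | potassium enolate (C8–O−, C8=C9) corresponding to 13, same (1S,2R) centres | C[C@]1(CC(=O)OCC[Si](C)(C)C)C=C([O-])CC[C@@H]1C(C)(C)C(=O)OCC[Si](C)(C)C.[K+] | intermediate
15 | potassium dienolate of 16 (C8–O−, C8=C9, C9 bearing ethenyl), C5 S and C10 R unchanged | C=CC1=C([O-])CC[C@H](C(C)(C)C(=O)OCC[Si](C)(C)C)[C@@]1(C)CC(=O)OCC[Si](C)(C)C.[K+] | intermediate
16 | 2-(trimethylsilyl)ethyl 2-[(1S,2R,3S)-3-ethenyl-2-methyl-4-oxo-2-{2-oxo-2-[2-(trimethylsilyl)ethoxy]ethyl}cyclohexyl]-2-methylpropanoate | C=C[C@@H]1C(=O)CC[C@H](C(C)(C)C(=O)OCC[Si](C)(C)C)[C@@]1(C)CC(=O)OCC[Si](C)(C)C | intermediate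
17 | 2-(trimethylsilyl)ethyl 2-[(1S,2R,3R)-3-ethenyl-2-methyl-4-methylidene-2-{2-oxo-2-[2-(trimethylsilyl)ethoxy]ethyl}cyclohexyl]-2-methylpropanoate | C=C[C@@H]1C(=C)CC[C@H](C(C)(C)C(=O)OCC[Si](C)(C)C)[C@@]1(C)CC(=O)OCC[Si](C)(C)C | intermediate
18 | organomercurial: the (1S,2R,3S,4S)-4-[(acetyloxymercurio)methyl]-3-ethenyl-4-hydroxy analogue of 19 | C=C[C@@H]1[C@@](C[Hg]OC(C)=O)(O)CC[C@H](C(C)(C)C(=O)OCC[Si](C)(C)C)[C@@]1(C)CC(=O)OCC[Si](C)(C)C | intermediate
19 | 2-(trimethylsilyl)ethyl 2-[(1S,2R,3S,4S)-3-ethenyl-4-hydroxy-2,4-dimethyl-2-{2-oxo-2-[2-(trimethylsilyl)ethoxy]ethyl}cyclohexyl]-2-methylpropanoate | C=C[C@@H]1[C@@](C)(O)CC[C@H](C(C)(C)C(=O)OCC[Si](C)(C)C)[C@@]1(C)CC(=O)OCC[Si](C)(C)C | intermediate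
20 | ethyl but-2-ynoate | CC#CC(=O)OCC | starting material
21 | ethyl (2Z)-3-iodobut-2-enoate | C/C(I)=C/C(=O)OCC | intermediate
22 | (2Z)-3-iodobut-2-en-1-ol | C/C(I)=C/CO | intermediate
23 | B-alkyl-9-borabicyclo[3.3.1]nonane from hydroboration of the ethenyl group of 19 (boron on C12) | B1(CC[C@@H]2[C@@](C)(O)CC[C@H](C(C)(C)C(=O)OCC[Si](C)(C)C)[C@@]2(C)CC(=O)OCC[Si](C)(C)C)C3CCCC1CCC3 | intermediate
24 | 2-(trimethylsilyl)ethyl 2-[(1S,2R,3S,4S)-4-hydroxy-3-[(3Z)-5-hydroxy-3-methylpent-3-en-1-yl]-2,4-dimethyl-2-{2-oxo-2-[2-(trimethylsilyl)ethoxy]ethyl}cyclohexyl]-2-methylpropanoate | OC/C=C(/C)CC[C@@H]1[C@@](C)(O)CC[C@H](C(C)(C)C(=O)OCC[Si](C)(C)C)[C@@]1(C)CC(=O)OCC[Si](C)(C)C | intermediate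
25 | 2-(trimethylsilyl)ethyl 2-[(1S,2R,3S,4S)-4-hydroxy-3-{2-[(2S,3R)-3-(hydroxymethyl)-2-methyloxiran-2-yl]ethyl}-2,4-dimethyl-2-{2-oxo-2-[2-(trimethylsilyl)ethoxy]ethyl}cyclohexyl]-2-methylpropanoate | OC[C@H]1O[C@@]1(C)CC[C@@H]2[C@@](C)(O)CC[C@H](C(C)(C)C(=O)OCC[Si](C)(C)C)[C@@]2(C)CC(=O)OCC[Si](C)(C)C | intermediate
26 | 2-(trimethylsilyl)ethyl 2-[(2R,4aS,5R,6S,8aS)-2-[(1R)-1,2-dihydroxyethyl]-2,5,8a-trimethyl-5-{2-oxo-2-[2-(trimethylsilyl)ethoxy]ethyl}octahydro-2H-chromen-6-yl]-2-methylpropanoate | OC[C@@H](O)[C@@]1(C)CC[C@H]2[C@](C)(CC(=O)OCC[Si](C)(C)C)[C@@H](C(C)(C)C(=O)OCC[Si](C)(C)C)CC[C@]2(C)O1 | intermediate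
27 | 2-(trimethylsilyl)ethyl 2-[(1S,2R,3S,4S)-3-[(3Z)-5-[(tert-butoxycarbonyl)oxy]-3-methylpent-3-en-1-yl]-4-hydroxy-2,4-dimethyl-2-{2-oxo-2-[2-(trimethylsilyl)ethoxy]ethyl}cyclohexyl]-2-methylpropanoate | CC(C)(C)OC(=O)OC/C=C(/C)CC[C@@H]1[C@@](C)(O)CC[C@H](C(C)(C)C(=O)OCC[Si](C)(C)C)[C@@]1(C)CC(=O)OCC[Si](C)(C)C | intermediate
28 | 2-(trimethylsilyl)ethyl 2-[(2R,4aS,5R,6S,8aS)-2-ethenyl-2,5,8a-trimethyl-5-{2-oxo-2-[2-(trimethylsilyl)ethoxy]ethyl}octahydro-2H-chromen-6-yl]-2-methylpropanoate | C=C[C@@]1(C)CC[C@H]2[C@](C)(CC(=O)OCC[Si](C)(C)C)[C@@H](C(C)(C)C(=O)OCC[Si](C)(C)C)CC[C@]2(C)O1 | intermediate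
29 | 2-[(2R,4aS,5R,6S,8aS)-5-(carboxymethyl)-2-ethenyl-2,5,8a-trimethyloctahydro-2H-chromen-6-yl]-2-methylpropanoic acid | C=C[C@@]1(C)CC[C@H]2[C@](C)(CC(=O)O)[C@@H](C(C)(C)C(=O)O)CC[C@]2(C)O1 | intermediate
30 | cyclic seven-membered anhydride of 29 (oxepane-2,7-dione ring through C2–O–C3, all five stereocentres as in 29) | C=C[C@@]1(C)CC[C@H]2[C@]3(C)CC(=O)OC(=O)C(C)(C)[C@H]3CC[C@]2(C)O1 | intermediate
31 | 2-[(2R,4aS,5R,6S,8aS)-5-(2-{(2R)-2-[(2R,4aS,5R,6S,8aS)-2,5,8a-trimethyl-6-{2-methyl-1-oxo-1-[2-(trimethylsilyl)ethoxy]propan-2-yl}-5-{2-oxo-2-[2-(trimethylsilyl)ethoxy]ethyl}octahydro-2H-chromen-2-yl]-2-hydroxyethoxy}-2-oxoethyl)-2-ethenyl-2,5,8a-trimethyloctahydro-2H-chromen-6-yl]-2-methylpropanoic acid | C=C[C@@]1(C)CC[C@H]2[C@](C)(CC(=O)OC[C@@H](O)[C@@]3(C)CC[C@H]4[C@](C)(CC(=O)OCC[Si](C)(C)C)[C@@H](C(C)(C)C(=O)OCC[Si](C)(C)C)CC[C@]4(C)O3)[C@@H](C(C)(C)C(=O)O)CC[C@]2(C)O1 | intermediate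
32 | 2-[(2R,4aS,5R,6S,8aS)-5-(2-{(2R)-2-[(2R,4aS,5R,6S,8aS)-5-(carboxymethyl)-6-(2-carboxypropan-2-yl)-2,5,8a-trimethyloctahydro-2H-chromen-2-yl]-2-hydroxyethoxy}-2-oxoethyl)-2-ethenyl-2,5,8a-trimethyloctahydro-2H-chromen-6-yl]-2-methylpropanoic acid (CNP0271961.2) | C=C[C@@]1(C)CC[C@H]2[C@](C)(CC(=O)OC[C@@H](O)[C@@]3(C)CC[C@H]4[C@](C)(CC(=O)O)[C@@H](C(C)(C)C(=O)O)CC[C@]4(C)O3)[C@@H](C(C)(C)C(=O)O)CC[C@]2(C)O1 | target

**Step count**
Total steps: 21. Longest linear sequence: 13 steps (steps 1, 2, 5, 6, 9, 10, 11, 14, 17, 18, 19, 20, 21).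

**Three steps most likely to fail, with fallbacks**

Step 5 (proposed new enantioconvergent allylic alkylation). The hindered ester enolate may eliminate the π-allyl complex to a diene or attack with low selectivity. The fallback sets out from 1 and comes back at 7. Ketone 1 is reduced with (S)-2-methyl-CBS-oxazaborolidine and BH3·SMe2 to (1R)-2-methylcyclohex-2-en-1-ol F1. This is acylated with 4 (pyridine, DMAP) to (1R)-2-methylcyclohex-2-en-1-yl 2-methylpropanoate F2. An Ireland–Claisen rearrangement (LiN(iPr)2, Me3SiCl, THF, −78 °C → reflux) then runs through the silyl ketene acetal F3 and the trimethylsilyl ester F4 to 2-methyl-2-[(1S)-2-methylcyclohex-2-en-1-yl]propanoic acid F5, with suprafacial transfer of chirality from the carbinol carbon to C5. Mitsunobu esterification of F5 with 2-(trimethylsilyl)ethanol (PPh3, diisopropyl azodicarboxylate) gives 7.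

Step 9 (Michael addition to a hindered enone followed by enolate vinylation). The coupling may stall, lose enolate regiochemistry or give the conjugated isomer. The fallback sets out from 8 and comes back at 16 without metal catalysis. The Michael adduct 13 is generated as before and trapped in the same flask with acetaldehyde (−78 °C, tandem Mukaiyama–Michael/aldol, 1 M HCl work-up) to give the β-hydroxy ketone F6. Acid-catalysed dehydration (p-TsOH, toluene, 80 °C) gives the conjugated ethylidene ketone F7. Thermodynamic γ-deprotonation with KOt-Bu in t-BuOH/THF forms the extended dienolate 15, and kinetic α-protonation with acetic acid at −78 °C gives 16 (classical aldol condensation and deconjugative protonation).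

Step 18 (proposed new allylic etherification). The tertiary alkoxide may be too hindered, or the C13 selectivity may be low. The fallback sets out from diol 26 and comes back at 28 by a Corey–Winter olefination. 1,1′-Thiocarbonyldiimidazole (toluene, 80 °C) converts the 14,15-diol into the cyclic thionocarbonate F8. 1,3-Dimethyl-2-phenyl-1,3,2-diazaphospholidine (40 °C) then removes CO2 and sulfur to give 28, whose C13 configuration was already fixed by the epoxide opening of step 16.

**Further compounds**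
F1 | step 5 | (1R)-2-methylcyclohex-2-en-1-ol | CC1=CCCC[C@H]1O
F2 | step 5 | (1R)-2-methylcyclohex-2-en-1-yl 2-methylpropanoate | CC1=CCCC[C@H]1OC(=O)C(C)C
F3 | step 5 | trimethyl[(2-methyl-1-{[(1R)-2-methylcyclohex-2-en-1-yl]oxy}prop-1-en-1-yl)oxy]silane | CC1=CCCC[C@H]1OC(O[Si](C)(C)C)=C(C)C
F4 | step 5 | trimethylsilyl 2-methyl-2-[(1S)-2-methylcyclohex-2-en-1-yl]propanoate | CC1=CCCC[C@@H]1C(C)(C)C(=O)O[Si](C)(C)C
F5 | step 5 | 2-methyl-2-[(1S)-2-methylcyclohex-2-en-1-yl]propanoic acid | CC1=CCCC[C@@H]1C(C)(C)C(=O)O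
F6 | step 9 | 2-(trimethylsilyl)ethyl 2-[(1S,2R)-3-(1-hydroxyethyl)-2-methyl-4-oxo-2-{2-oxo-2-[2-(trimethylsilyl)ethoxy]ethyl}cyclohexyl]-2-methylpropanoate (mixture at C3 of the ring and at the carbinol carbon) | CC(O)C1C(=O)CC[C@H](C(C)(C)C(=O)OCC[Si](C)(C)C)[C@@]1(C)CC(=O)OCC[Si](C)(C)C
F7 | step 9 | 2-(trimethylsilyl)ethyl 2-[(1S,2R)-3-ethylidene-2-methyl-4-oxo-2-{2-oxo-2-[2-(trimethylsilyl)ethoxy]ethyl}cyclohexyl]-2-methylpropanoate (E/Z mixture) | CC=C1C(=O)CC[C@H](C(C)(C)C(=O)OCC[Si](C)(C)C)[C@@]1(C)CC(=O)OCC[Si](C)(C)C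
F8 | step 18 | cyclic thionocarbonate of 26: 2-(trimethylsilyl)ethyl 2-[(2R,4aS,5R,6S,8aS)-2,5,8a-trimethyl-5-{2-oxo-2-[2-(trimethylsilyl)ethoxy]ethyl}-2-[(4R)-2-sulfanylidene-1,3-dioxolan-4-yl]octahydro-2H-chromen-6-yl]-2-methylpropanoate | S=C1OC[C@@H](O1)[C@@]2(C)CC[C@H]3[C@](C)(CC(=O)OCC[Si](C)(C)C)[C@@H](C(C)(C)C(=O)OCC[Si](C)(C)C)CC[C@]3(C)O2
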